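The route rests on cutting the O–C6 bond of the 1,2-dioxane ring (numbering from the lactone carbonyl, C1). C6 carries a methyl group and a peroxide oxygen, which is the pattern left when a hydroperoxide adds in the Markovnikov sense to a 1,1-disubstituted alkene. The key step exploits this: Hg(OAc)2 makes the C3 hydroperoxide attack the C6 methylidene carbon in a 6-exo closure, forming the O–C6 bond, the dioxane ring and the C6 stereocentre in one operation, with CH2HgOAc as the latent C6 methyl. Its precursor is an acyclic (3S,4S)-3-hydroperoxy-4-ol carrying the C6=CH2 alkene, TBS ethers at C1 and C11, and a tail truncated at C11.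

Key step: step 11

Remark: atoms are numbered C1 (lactone carbonyl) to C16 (styryl carbon) throughout; TBS = tert-butyldimethylsilyl. Compounds 1, 5 and 21 and all named reagents are taken as purchased. The unwanted C6 epimer from step 11 is assumed to be removable by chromatography at the stage of 16 or 17.

Step 1
Reactants: 1 3-(TBSO)propanal
Product: 2 ethyl (Z)-5-(TBSO)-2-methylpent-2-enoate
Conditions: KN(SiMe3)2, 18-crown-6, THF, −78 °C
Reagents that add atoms: ethyl 2-[bis(2,2,2-trifluoroethoxy)phosphoryl]propanoate, CCOC(=O)C(C)P(=O)(OCC(F)(F)F)OCC(F)(F)F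
Why: Still–Gennari variant of the Horner–Wadsworth–Emmons olefination, in which the electron-poor phosphonate with a dissociated potassium counter-ion eliminates from the kinetic adduct and should give the (Z)-trisubstituted enoate whose geometry later fixes the C3/C4 relationship.

Step 2
Reactants: 2 ethyl (Z)-5-(TBSO)-2-methylpent-2-enoate
Product: 3 (Z)-5-(TBSO)-2-methylpent-2-en-1-ol
Conditions: i-Bu2AlH, CH2Cl2, −78 °C; aq. KNa tartrate
Reagents that add atoms: none
Why: Hydride 1,2-reduction of the unsaturated ester to the allylic alcohol at low temperature leaves the silyl ether and the Z geometry untouched.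

Step 3
Reactants: 3 (Z)-5-(TBSO)-2-methylpent-2-en-1-ol
Product: 4 (Z)-5-bromo-4-methylpent-3-en-1-yl TBS ether
Conditions: CBr4, PPh3, CH2Cl2, 0 °C
Reagents that add atoms: carbon tetrabromide, BrC(Br)(Br)Br
Why: Appel reaction, in which bromide displaces the oxyphosphonium group at the unhindered primary allylic carbon (C5) without allylic transposition or Z/E change.

Step 4
Reactants: 5 (R)-citronellal
Product: 6 (4R)-4,8-dimethylnon-7-en-1-yne
Conditions: K2CO3, MeOH, 0 °C to rt
Reagents that add atoms: dimethyl (1-diazo-2-oxopropyl)phosphonate, COP(=O)(OC)C(=[N+]=[N-])C(C)=O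
Why: Seyferth–Gilbert homologation in its Ohira–Bestmann form turns the aldehyde carbon (future C6) into a terminal alkyne under mild carbonate conditions, and the C8 stereocentre, being β to the carbonyl, cannot epimerise.

Step 5
Reactants: 6 (4R)-4,8-dimethylnon-7-en-1-yne
Product: 8 (4R)-2-bromo-4,8-dimethylnona-1,7-diene, via alkenylborane 7 (not isolated)
Conditions: B-Br-9-BBN, CH2Cl2, 0 °C; then AcOH, 0 °C to rt
Reagents that add atoms: B-bromo-9-borabicyclo[3.3.1]nonane, BrB1C2CCCC1CCC2
Why: syn-Bromoboration of the terminal alkyne puts bromine on the internal carbon and boron on the terminal one, and protodeboronation with acetic acid gives the 2-bromo-1-alkene while the trisubstituted alkene is inert to the haloborane.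

Step 6
Reactants: 8 (4R)-2-bromo-4,8-dimethylnona-1,7-diene
Product: 10 (4R)-6-bromo-4-methylhept-6-en-1-ol, via aldehyde 9 (not isolated)
Conditions: O3, CH2Cl2–MeOH, −78 °C (Sudan Red 7B end point); then NaBH4, −78 to 0 °C
Reagents that add atoms: ozone, [O-][O+]=O
Why: Indicator-controlled ozonolysis cleaves the electron-rich trisubstituted alkene much faster than the electron-poor bromoalkene, and borohydride reduction of the peroxidic products gives the primary alcohol (future C11–OH).

Step 7
Reactants: 10 (4R)-6-bromo-4-methylhept-6-en-1-ol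
Product: 11 (4R)-6-bromo-4-methylhept-6-en-1-yl TBS ether
Conditions: TBSCl, imidazole, DMF, rt
Reagents that add atoms: tert-butyldimethylsilyl chloride, CC(C)(C)[Si](C)(C)Cl
Why: Standard imidazole-mediated silylation of a primary alcohol, giving the same protecting group at C11 as at C1 so that both are removed together later.

Step 8
Reactants: 11 (4R)-6-bromo-4-methylhept-6-en-1-yl TBS ether; 4 (Z)-5-bromo-4-methylpent-3-en-1-yl TBS ether
Product: 13 (3Z,8R)-1,11-bis(TBSO)-4,8-dimethyl-6-methylideneundec-3-ene, via Grignard reagent 12 (not isolated)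
Conditions: Mg, THF, 45 °C; then 4, CuBr·SMe2 (10 mol%), THF, −30 to 0 °C
Reagents that add atoms: none
Why: Copper-catalysed cross-coupling of an alkenyl Grignard reagent with a primary allylic bromide proceeds by SN2-type substitution at C5 with retention of the Z alkene, forming the C5–C6 bond of the skipped diene.

Step 9
Reactants: 13 (3Z,8R)-1,11-bis(TBSO)-4,8-dimethyl-6-methylideneundec-3-ene
Product: 14 (3R,4S,8R)-1,11-bis(TBSO)-3,4-epoxy-4,8-dimethyl-6-methylideneundecane
Conditions: D-fructose-derived Shi ketone (30 mol%), KHSO5 (triple salt), K2CO3, Bu4NHSO4, MeCN–CH2(OMe)2, aq. Na2B4O7/Na2EDTA, 0 °C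
Reagents that add atoms: potassium peroxymonosulfate, [K+].[O-]S(=O)(=O)OO
Why: Shi asymmetric epoxidation, in which the electrophilic chiral dioxirane prefers the electron-rich trisubstituted alkene over the 1,1-disubstituted one and the spiro transition state of the D-fructose-derived ketone delivers oxygen to the face giving the (3R,4S)-epoxide, so C4 is set for good and C3 provisionally.

Step 10
Reactants: 14 (3R,4S,8R)-1,11-bis(TBSO)-3,4-epoxy-4,8-dimethyl-6-methylideneundecane
Product: 15 (3S,4S,8R)-1,11-bis(TBSO)-3-hydroperoxy-4,8-dimethyl-6-methylideneundecan-4-ol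
Conditions: H2O2·urea (excess), Cs2CO3 (0.5 equiv), DMF, 0 to 30 °C
Reagents that add atoms: hydrogen peroxide, OO
Why: Base-mediated perhydrolysis of an epoxide, in which the hydroperoxide anion (an α-effect nucleophile, more reactive in the dipolar aprotic medium) opens the ring by SN2 attack at the less substituted C3 with inversion (3R to 3S) while C4 keeps its oxygen; excess H2O2 keeps the tertiary alkoxide protonated so that fragmentation of the β-hydroxy hydroperoxide is suppressed, and acid, which would place the peroxide on C4, is avoided.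

Step 11
Reactants: 15 (3S,4S,8R)-1,11-bis(TBSO)-3-hydroperoxy-4,8-dimethyl-6-methylideneundecan-4-ol
Product: 16 (3S,4S,6R)-6-[(acetoxymercurio)methyl]-3-[2-(TBSO)ethyl]-6-[(2R)-5-(TBSO)-2-methylpentyl]-4-methyl-1,2-dioxan-4-ol
Conditions: Hg(OAc)2, CH2Cl2, 0 °C to rt; C6 epimers separated on silica
Reagents that add atoms: mercury diacetate, CC(=O)O[Hg]OC(C)=O
Why: Hg(OAc)2 adds reversibly to the only alkene to give a mercurinium ion, and the terminal oxygen of the C3 hydroperoxide attacks the more substituted carbon C6 anti to mercury with loss of acetic acid; this is the intramolecular peroxymercuration of an alkenyl hydroperoxide, a known route to 1,2-dioxanes. The 1,2-dioxane closes in a 6-exo-trig mode through a chair in which the C3 arm and the C4 methyl are equatorial and the C4 hydroxyl is axial. C6, the one new stereocentre, is set by the alkene face that the peroxide oxygen attacks, that is by whether C7 or the CH2Hg group takes the axial site syn to the C4 hydroxyl; this bias is weak, so both C6 epimers are expected and the (6R) isomer, with CH2Hg cis to the C4 methyl, is isolated by chromatography. Regioselectivity (6-exo Markovnikov over 7-endo) is secured by the 1,1-disubstitution of the alkene, which localises positive charge on C6. Chemoselectivity is secured by the substrate, since the tertiary C4 hydroxyl could only close a four-membered ring, the silyl ethers are inert to divalent mercury and no second alkene is present.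

Step 12
Reactants: 16 (3S,4S,6R)-6-[(acetoxymercurio)methyl]-3-[2-(TBSO)ethyl]-6-[(2R)-5-(TBSO)-2-methylpentyl]-4-methyl-1,2-dioxan-4-ol
Product: 17 (3S,4S,6R)-3-[2-(TBSO)ethyl]-6-[(2R)-5-(TBSO)-2-methylpentyl]-4,6-dimethyl-1,2-dioxan-4-ol
Conditions: NaBH4, 3 M aq. NaOH, CH2Cl2, 0 °C
Reagents that add atoms: none
Why: Hydride demercuration, in which borohydride converts C–HgOAc into an alkylmercury hydride that collapses through a primary alkyl radical; at 0 °C with excess hydride, hydrogen transfer should outrun attack of the radical on the O–O bond, and no stereocentre is touched.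

Step 13
Reactants: 17 (3S,4S,6R)-3-[2-(TBSO)ethyl]-6-[(2R)-5-(TBSO)-2-methylpentyl]-4,6-dimethyl-1,2-dioxan-4-ol
Product: 18 (3S,4S,6R)-3-(2-hydroxyethyl)-6-[(2R)-5-hydroxy-2-methylpentyl]-4,6-dimethyl-1,2-dioxan-4-ol
Conditions: HF·pyridine, pyridine, THF, 0 °C to rt
Reagents that add atoms: none
Why: Fluoride-mediated cleavage of both primary silyl ethers under buffered, non-basic conditions leaves the tertiary alcohol and the dialkyl peroxide intact.

Step 14
Reactants: 18 (3S,4S,6R)-3-(2-hydroxyethyl)-6-[(2R)-5-hydroxy-2-methylpentyl]-4,6-dimethyl-1,2-dioxan-4-ol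
Product: 20 (4R)-5-[(1S,4R,6S)-4,6-dimethyl-8-oxo-2,3,7-trioxabicyclo[4.3.0]nonan-4-yl]-4-methylpentanal, via lactol aldehyde 19 (not isolated)
Conditions: TEMPO (20 mol%), PhI(OAc)2, CH2Cl2, rt
Reagents that add atoms: none
Why: Oxoammonium oxidation (TEMPO/PhI(OAc)2) takes both primary alcohols to aldehydes; the C1 aldehyde is captured by the C4 hydroxyl as a five-membered lactol that is oxidised on to the cis-fused γ-lactone, whereas the C11 aldehyde stays at that level in anhydrous CH2Cl2.

Step 15
Reactants: 21 1-phenylprop-2-en-1-ol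
Product: 23 ethyl (E)-5-phenylpent-4-enoate, via ketene acetal 22 (not isolated)
Conditions: CH3C(OEt)3, EtCO2H (cat.), 140 °C, EtOH distilled off
Reagents that add atoms: triethyl orthoacetate, CCOC(C)(OCC)OCC
Why: Johnson–Claisen rearrangement, in which the mixed ketene acetal rearranges through a chair transition state with phenyl equatorial to give the (E)-styryl alkene.

Step 16
Reactants: 23 ethyl (E)-5-phenylpent-4-enoate
Product: 24 (E)-5-phenylpent-4-en-1-ol
Conditions: LiAlH4, THF, 0 °C
Reagents that add atoms: none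
Why: Hydride reduction of the ester to the primary alcohol does not touch the isolated styrene double bond.

Step 17
Reactants: 24 (E)-5-phenylpent-4-en-1-ol
Product: 25 1-phenyl-5-{[(E)-5-phenylpent-4-en-1-yl]sulfanyl}-1H-tetrazole
Conditions: 1-phenyl-1H-tetrazole-5-thiol, PPh3, DIAD, THF, 0 °C to rt
Reagents that add atoms: 1-phenyl-1H-tetrazole-5-thiol, Sc1nnnn1-c1ccccc1
Why: Mitsunobu reaction, in which the acidic heteroaryl thiol displaces the activated primary alcohol to form the C–S bond.

Step 18
Reactants: 25 1-phenyl-5-{[(E)-5-phenylpent-4-en-1-yl]sulfanyl}-1H-tetrazole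
Product: 27 1-phenyl-5-{[(E)-5-phenylpent-4-en-1-yl]sulfonyl}-1H-tetrazole, via sulfoxide 26 (not isolated)
Conditions: (NH4)6Mo7O24·4H2O (10 mol%), 30% aq. H2O2, EtOH, 0 °C to rt
Reagents that add atoms: hydrogen peroxide, OO
Why: Molybdate-catalysed peroxide oxidation of the sulfide through the sulfoxide to the sulfone is selective for sulfur over the styrene double bond.

Step 19
Reactants: 27 1-phenyl-5-{[(E)-5-phenylpent-4-en-1-yl]sulfonyl}-1H-tetrazole; 20 (4R)-5-[(1S,4R,6S)-4,6-dimethyl-8-oxo-2,3,7-trioxabicyclo[4.3.0]nonan-4-yl]-4-methylpentanal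
Product: 29 (1S,4R,6S)-4,6-dimethyl-4-[(2R,5E,9E)-2-methyl-10-phenyldeca-5,9-dien-1-yl]-2,3,7-trioxabicyclo[4.3.0]nonan-8-one, via sulfonyl carbanion 28 (not isolated)
Conditions: KN(SiMe3)2 (slightly less than the sulfone), DME, −78 °C; then 20, −78 to −20 °C
Reagents that add atoms: none
Why: Julia–Kocienski olefination, in which the pre-formed potassium carbanion of the phenyltetrazolyl sulfone adds to the C11 aldehyde and Smiles rearrangement with loss of SO2 and the tetrazolone should give the (E)-C11=C12 alkene; with no excess amide base at low temperature, the lactone α-protons and the β-peroxide should be spared.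

Compound list
1 | 3-[(tert-butyldimethylsilyl)oxy]propanal | O=CCCO[Si](C)(C)C(C)(C)C | starting material
2 | ethyl (Z)-5-[(tert-butyldimethylsilyl)oxy]-2-methylpent-2-enoate | CCOC(=O)/C(C)=C\CCO[Si](C)(C)C(C)(C)C | intermediate
3 | (Z)-5-[(tert-butyldimethylsilyl)oxy]-2-methylpent-2-en-1-ol | OC/C(C)=C\CCO[Si](C)(C)C(C)(C)C | intermediate
4 | {[(Z)-5-bromo-4-methylpent-3-en-1-yl]oxy}(tert-butyl)dimethylsilane | BrC/C(C)=C\CCO[Si](C)(C)C(C)(C)C | intermediate
5 | (R)-citronellal, (3R)-3,7-dimethyloct-6-enal | C[C@H](CCC=C(C)C)CC=O | starting material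
6 | (4R)-4,8-dimethylnon-7-en-1-yne | C[C@H](CCC=C(C)C)CC#C | intermediate
7 | 9-[(1Z,4R)-2-bromo-4,8-dimethylnona-1,7-dien-1-yl]-9-borabicyclo[3.3.1]nonane (formed in the flask) | C[C@H](CCC=C(C)C)C/C(Br)=C/B1C2CCCC1CCC2 | intermediate
8 | (4R)-2-bromo-4,8-dimethylnona-1,7-diene | C[C@H](CCC=C(C)C)CC(Br)=C | intermediate
9 | (4R)-6-bromo-4-methylhept-6-enal (formed in the flask) | C[C@H](CCC=O)CC(Br)=C | intermediate
10 | (4R)-6-bromo-4-methylhept-6-en-1-ol | C[C@H](CCCO)CC(Br)=C | intermediate
11 | {[(4R)-6-bromo-4-methylhept-6-en-1-yl]oxy}(tert-butyl)dimethylsilane | C[C@H](CCCO[Si](C)(C)C(C)(C)C)CC(Br)=C | intermediate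
12 | bromo{(4R)-7-[(tert-butyldimethylsilyl)oxy]-4-methylhept-1-en-2-yl}magnesium (formed in the flask) | C[C@H](CCCO[Si](C)(C)C(C)(C)C)CC(=C)[Mg]Br | intermediate
13 | (3Z,8R)-1,11-bis[(tert-butyldimethylsilyl)oxy]-4,8-dimethyl-6-methylideneundec-3-ene | C[C@H](CCCO[Si](C)(C)C(C)(C)C)CC(=C)C/C(C)=C\CCO[Si](C)(C)C(C)(C)C | intermediate
14 | (3R,4S,8R)-1,11-bis[(tert-butyldimethylsilyl)oxy]-3,4-epoxy-4,8-dimethyl-6-methylideneundecane | C[C@H](CCCO[Si](C)(C)C(C)(C)C)CC(=C)C[C@]1(C)O[C@@H]1CCO[Si](C)(C)C(C)(C)C | intermediate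
15 | (3S,4S,8R)-1,11-bis[(tert-butyldimethylsilyl)oxy]-3-hydroperoxy-4,8-dimethyl-6-methylideneundecan-4-ol | C[C@H](CCCO[Si](C)(C)C(C)(C)C)CC(=C)C[C@](C)(O)[C@H](CCO[Si](C)(C)C(C)(C)C)OO | intermediate
16 | (3S,4S,6R)-6-[(acetoxymercurio)methyl]-3-{2-[(tert-butyldimethylsilyl)oxy]ethyl}-6-{(2R)-5-[(tert-butyldimethylsilyl)oxy]-2-methylpentyl}-4-methyl-1,2-dioxan-4-ol | C[C@H](CCCO[Si](C)(C)C(C)(C)C)C[C@]1(C[Hg]OC(C)=O)C[C@](C)(O)[C@H](CCO[Si](C)(C)C(C)(C)C)OO1 | intermediate
17 | (3S,4S,6R)-3-{2-[(tert-butyldimethylsilyl)oxy]ethyl}-6-{(2R)-5-[(tert-butyldimethylsilyl)oxy]-2-methylpentyl}-4,6-dimethyl-1,2-dioxan-4-ol | C[C@H](CCCO[Si](C)(C)C(C)(C)C)C[C@]1(C)C[C@](C)(O)[C@H](CCO[Si](C)(C)C(C)(C)C)OO1 | intermediate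
18 | (3S,4S,6R)-3-(2-hydroxyethyl)-6-[(2R)-5-hydroxy-2-methylpentyl]-4,6-dimethyl-1,2-dioxan-4-ol | C[C@H](CCCO)C[C@]1(C)C[C@](C)(O)[C@H](CCO)OO1 | intermediate
19 | (4R)-5-[(1S,4R,6S)-8-hydroxy-4,6-dimethyl-2,3,7-trioxabicyclo[4.3.0]nonan-4-yl]-4-methylpentanal (lactol, both C8 epimers, formed in the flask) | C[C@H](CCC=O)C[C@]1(C)C[C@]2(C)OC(O)C[C@@H]2OO1 | intermediate
20 | (4R)-5-[(1S,4R,6S)-4,6-dimethyl-8-oxo-2,3,7-trioxabicyclo[4.3.0]nonan-4-yl]-4-methylpentanal | C[C@H](CCC=O)C[C@]1(C)C[C@]2(C)OC(=O)C[C@@H]2OO1 | intermediate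
21 | 1-phenylprop-2-en-1-ol (racemic) | OC(C=C)c1ccccc1 | starting material
22 | [1-(1-ethoxyethenyloxy)prop-2-en-1-yl]benzene (formed in the flask) | C=C(OCC)OC(C=C)c1ccccc1 | intermediate
23 | ethyl (E)-5-phenylpent-4-enoate | CCOC(=O)CC/C=C/c1ccccc1 | intermediate
24 | (E)-5-phenylpent-4-en-1-ol | OCCC/C=C/c1ccccc1 | intermediate
25 | 1-phenyl-5-{[(E)-5-phenylpent-4-en-1-yl]sulfanyl}-1H-tetrazole | C(CC/C=C/c1ccccc1)Sc1nnnn1-c1ccccc1 | intermediate
26 | 1-phenyl-5-{[(E)-5-phenylpent-4-en-1-yl]sulfinyl}-1H-tetrazole (racemic at sulfur, formed in the flask) | O=S(CCC/C=C/c1ccccc1)c1nnnn1-c1ccccc1 | intermediate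
27 | 1-phenyl-5-{[(E)-5-phenylpent-4-en-1-yl]sulfonyl}-1H-tetrazole | O=S(=O)(CCC/C=C/c1ccccc1)c1nnnn1-c1ccccc1 | intermediate
28 | potassium salt of the α-sulfonyl carbanion of 27 (formed in the flask) | [K+].[CH-](CC/C=C/c1ccccc1)S(=O)(=O)c1nnnn1-c1ccccc1 | intermediate
29 | (1S,4R,6S)-4,6-dimethyl-4-[(2R,5E,9E)-2-methyl-10-phenyldeca-5,9-dien-1-yl]-2,3,7-trioxabicyclo[4.3.0]nonan-8-one (CNP0365311.2) | C[C@H](CC/C=C/CC/C=C/c1ccccc1)C[C@]1(C)C[C@]2(C)OC(=O)C[C@@H]2OO1 | target

Total step count: 19. Longest linear sequence: 12 steps, from (R)-citronellal 5 through steps 4–14 and 19 to 29.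

Steps most likely to fail

Step 11. The process at risk is poor facial discrimination at C6 during the ring closure, possibly compounded by organomercury epimers that resist separation. As a fallback starting from 15, the ring would be closed with an iodonium source (N-iodosuccinimide, CH2Cl2, 0 °C). This reversible 6-exo iodoperoxidation has a different selectivity profile and should give the neutral (3S,4S,6R)-3-[2-(TBSO)ethyl]-6-[(2R)-5-(TBSO)-2-methylpentyl]-6-(iodomethyl)-4-methyl-1,2-dioxan-4-ol F1, whose C6 epimers are ordinary compounds for silica chromatography. Radical deiodination (Bu3SnH at high concentration, Et3B/air, toluene, 0 °C) then rejoins the route at 17.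

Step 10. The process at risk is sluggish SN2 opening at the hindered secondary epoxide carbon, so that base-induced decomposition of H2O2 or fragmentation of the β-hydroxy hydroperoxide takes over. As a fallback starting from 14, a protected peroxide nucleophile would be used. The cesium salt of 2-methoxyprop-2-yl hydroperoxide (reagent from ozonolysis of 2,3-dimethylbut-2-ene in MeOH; CsOH·H2O, DMF, rt to 40 °C) should open the epoxide at C3 with the same inversion to give the base-stable (3S,4S,8R)-1,11-bis(TBSO)-3-[(2-methoxypropan-2-yl)peroxy]-4,8-dimethyl-6-methylideneundecan-4-ol F2, which can be purified. Brief treatment with AcOH–THF–H2O at 0 °C releases the hydroperoxide and the route is rejoined at 15.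

Step 12. The process at risk is attack of the primary radical on the neighbouring O–O bond (epoxide formation with opening of the dioxane) before hydrogen transfer. As a fallback starting from 16, bromodemercuration (Br2, pyridine, CH2Cl2, 0 °C) should give the (3S,4S,6R)-6-(bromomethyl)-3-[2-(TBSO)ethyl]-6-[(2R)-5-(TBSO)-2-methylpentyl]-4-methyl-1,2-dioxan-4-ol F3. Its reduction with Bu3SnH in the presence of catalytic PhSeSePh, which generates benzeneselenol as a much faster hydrogen-atom donor, returns to 17.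

Further compounds
F1 | step 11 | (3S,4S,6R)-3-{2-[(tert-butyldimethylsilyl)oxy]ethyl}-6-{(2R)-5-[(tert-butyldimethylsilyl)oxy]-2-methylpentyl}-6-(iodomethyl)-4-methyl-1,2-dioxan-4-ol | C[C@H](CCCO[Si](C)(C)C(C)(C)C)C[C@]1(CI)C[C@](C)(O)[C@H](CCO[Si](C)(C)C(C)(C)C)OO1
F2 | step 10 | (3S,4S,8R)-1,11-bis[(tert-butyldimethylsilyl)oxy]-3-[(2-methoxypropan-2-yl)peroxy]-4,8-dimethyl-6-methylideneundecan-4-ol | C[C@H](CCCO[Si](C)(C)C(C)(C)C)CC(=C)C[C@](C)(O)[C@H](CCO[Si](C)(C)C(C)(C)C)OOC(C)(C)OC
F3 | step 12 | (3S,4S,6R)-6-(bromomethyl)-3-{2-[(tert-butyldimethylsilyl)oxy]ethyl}-6-{(2R)-5-[(tert-butyldimethylsilyl)oxy]-2-methylpentyl}-4-methyl-1,2-dioxan-4-ol | C[C@H](CCCO[Si](C)(C)C(C)(C)C)C[C@]1(CBr)C[C@](C)(O)[C@H](CCO[Si](C)(C)C(C)(C)C)OO1
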